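## The problem

Compound 30 is a 2,4-cis-4-arylflavan. Its chroman core (benzo ring A fused to pyran ring C; O1, C2, C3, C4, C4a, C5–C8, C8a) carries a 4-hydroxyphenyl ring B on C2 and, through the C4–C1' carbon–carbon bond, a 3-dodecanoyl-2,4,6-trihydroxyphenyl ring D on C4. Both stereocentres, C2 and C4, are R and lie 1,3-cis across ring C. C4 is a diarylmethine that no later step can correct. C2 is a benzylic ether carbon next to a para-oxygenated aryl group and ionises easily, so C4 can dictate C2 but not the reverse, and only C4 needs absolute control. Five free phenols, the acylphloroglucinol and two acid-labile bonds limit the late chemistry: O1–C2, and C4–C1', which ipso-protonation of ring D breaks to a cation stabilised by O1 and the C7 oxygen. Strong Brønsted or Lewis acid is therefore excluded late in the route, and the protecting groups must leave under neutral conditions. Ring D needs one acyl group on one of its two equivalent free carbons, in a molecule that finally holds two further oxygenated arenes. Ring A carries oxygen only at C8a and C7 and carbon only at C4a, with C5, C6 and C8 unsubstituted. This is the pattern a vinylketene and an oxygenated alkyne produce: C8a from the ketene carbonyl, C7 and C8 from the ynol ether, C4a–C5 from an alkene already attached to C4. Ring A can therefore be built last on an open chain that already holds C4, and ring D can be functionalised while it is still the only activated arene.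

## Retrosynthesis

**Protecting groups (30 ⇒ 29 ⇒ 28).** Four O–benzyl bonds and one O–Si bond are cut. Hydrogenolysis and fluoride are neutral; methyl or methoxymethyl ethers would need Lewis or Brønsted acid, which O1–C2 and C4–C1' do not tolerate. The forward steps must spare the hindered aryl ketone and the benzylic O1–C2 bond.

**Acyl group (28 ⇒ 23 + 26; 26 ⇒ 24 + 25).** The C3'–C(=O) bond is cut to aryllithium 27, made from bromide 23, and Weinreb amide 26. A Friedel–Crafts acylation of a bromine-free flavan would be shorter, but ring A of such a compound is a resorcinol diether that competes, and the acidic medium endangers C4–C1'. The bromine marks the position instead. This removes the C12 chain and a ketone that could not pass the earlier enolate and ketene chemistry. The forward reaction asks that bromine–lithium exchange outrun any deprotonation and that addition stop at the ketone.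

**Ring C (23 ⇒ 22).** The O1–C2 bond is cut to phenol 22, which carries a silylated benzylic carbinol. Cutting C4–C1' instead (flavan-4-yl cation plus a phloroglucinol) would need acid on the finished skeleton and leaves C4 without absolute control. The precursor is an open 1,3-diarylpropyl chain on a phenol. The forward closure must let C4 set C2.

**Ring A (22 ⇒ 13 + 17).** Four bonds are cut: C5–C6, C6–C7, C8–C8a and C4a–C8a, back to diazo enone 13 and (triisopropylsilyloxy)ethyne 17. The neighbouring cut C4–C4a (a resorcinol attacking a benzylic cation) would give ortho/para mixtures and a racemic C4. The benzannulation places the free hydroxyl at C8a, the silylated oxygen at C7 and only carbon at C4a by polarity alone. The precursor has one arene fewer and is an open chain. The forward reaction must leave the allylic, benzylic stereocentre untouched.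

**Diazo enone (13 ⇒ 11 ⇒ 9 + 10).** The diazo group comes from methyl ketone 11 by diazo transfer, and the C3=C4 alkene of 11 from terminal alkene 9 and methyl vinyl ketone 10 by cross-metathesis. An aldehyde/olefination route would pass through an epimerisable α-aryl aldehyde; metathesis never makes the stereocentre acidic.

**Carbinol (9 ⇒ 8 ⇒ 7).** The O–Si bond and the carbinol C–H bond are cut back to ketone 7. The hydroxyl must be masked through the enolate and ketene steps. Its configuration is set as (S), so that an invertive closure would also lead to the cis-flavan.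

**Stereocentre (7 ⇒ 5 + 6).** The bond between the future C4 and C4a is cut: conjugate addition of a vinyl group from 6 to chalcone 5. An iridium-catalysed allylic alkylation of a ring D cinnamyl carbonate would give the same ketone. It needs three more steps, and its doubly ortho-substituted, easily ionised electrophile invites a racemic background reaction. The forward reaction needs face selectivity on a hindered, electron-rich enone.

**Chalcone and ring D handle (5 ⇒ 3 + 4; 3 ⇒ 2 ⇒ 1).** The enone C=C is cut by aldol condensation to aldehyde 3 and ketone 4. The C–Br bond of 3 is cut back to 2, and the benzyl ethers of 2 to 1. At this stage ring D is the only activated arene and its two free carbons are equivalent.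

**Alkyne (17 ⇒ 16 ⇒ 14).** The C–H terminus comes from C-silylated ynol ether 16 by C-desilylation, and 16 from ethynyltrimethylsilane 14 by oxidation of its acetylide and O-silylation.

## Roads not taken

**Alternative 1:** Ring D is opened between its acyl-bearing carbon and the neighbouring hydroxyl-bearing carbon. The precursor is methyl 2-flavanyl-3,5,7-trioxooctadecanoate A1; methanolic KOH or Mg(OMe)2 would drive its C6 methylene onto the ester carbonyl and aromatise to the 7,4'-dibenzyl ether A2 of the target. The merit is real: the dodecanoyl group arrives with ring D, so no halogen handle and no late acylation are needed, only two benzyl groups are carried, and one hydrogenolysis ends the route. The weak points lie in A1. A 3,5,7-trioxo ester has several cyclisation modes (aldol from C2 onto C7, lactonisation of the C5 enol onto the ester to a 4-hydroxypyranone) besides the wanted Claisen closure, and substitution at C2 by a bulky flavanyl group slows the wanted one. A1 also presupposes an enantioselective route to a 4-alkylflavan, which moves the C4 problem without solving it. In placing the acyl group this road is better than the chosen one. The chosen plan sets against it a ring construction with a single reaction channel and a catalytic origin for C4.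

**Alternative 2:** One carbon (the future C3) is removed from ring C, giving the 2,3-diarylbenzofuran A3. Dichlorocarbene from Cl3CCO2Na would add to the furan C2=C3 bond, and opening of the dichlorocyclopropane would give the 3-chloro-4-arylflavylium chloride A4. The precursor is fully aromatic and can be assembled convergently by arylation chemistry, and the skeleton is reached in fewer steps than in the chosen plan. For this target the step is badly placed. The furan double bond is tetrasubstituted and flanked by a 2,6-dibenzyloxyaryl group, while the carbene has an easier target in the trialkoxybenzene ring D. A4 is also flat: both stereocentres would have to come from a reduction that removes chlorine as well. Hydrogenation should give the cis isomer, but absolute control over a 2,4-diarylflavylium reduction cannot be relied on, and ring D would still need acylation with ring A present. The chosen plan is longer but controls C4 by a catalyst and C2 by C4.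

**Alternative 3:** Oxygen O1 is removed from ring C, giving the 3-arylindanone A5. Buffered mCPBA would insert oxygen between the carbonyl carbon and the ring A carbon to give the 4-aryldihydrocoumarin A6, with retention at the untouched stereocentre. This road is conventional and operationally simpler than a photochemical benzannulation. The stereocentre can be set in the indanone by established asymmetric methods, and ring B can be added to the lactone and the pyran closed by the same kind of O1–C2 closure used here. In step count it is comparable. Its weak points are the peracid, which meets a tribenzyloxyphenyl ring prone to oxidation, and the aryl migration, which has no para donor on the migrating carbon. The lactone must also be converted into a 2-arylchroman through an aryl-metal addition liable to over-addition. The asymmetric entry to A5 meets the same hindered ring D as step 4 of the chosen route. The chosen plan sets against it a ring A whose oxygen pattern arises with no oxidant near ring D, and a chain in which ring B and its carbinol are in place before ring A exists.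

Key step: step 11

Remarks on the chemistry: (a) the (S,S) antipode of the diene ligand in step 4, (1S,4S)-2,5-diphenylbicyclo[2.2.2]octa-2,5-diene, is assumed to deliver the vinyl group to the enone face that gives (3R)-7; if the opposite sense is found, the (R,R) ligand is used. (b) Compounds with the unsymmetrical ring D next to the stereocentre may show slowly interconverting rotamers about the bond to C1'; these are conformers of one compound. (c) Intermediates 19 and 21 are mixtures of epimers at a transient ring carbon that aromatisation removes.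

## Route

Step 1
Reactants: 1 2,4,6-trihydroxybenzaldehyde
Product: 2 2,4,6-tris(benzyloxy)benzaldehyde
Conditions: BnBr (3.6 equiv), K2CO3, DMF, 60 °C
Reagents that add atoms: benzyl bromide, BrCc1ccccc1
Why: Williamson etherification of the three phenols; the two hydroxyls hydrogen-bonded to the aldehyde react last and need the excess of halide and gentle heating.

Step 2
Reactants: 2 2,4,6-tris(benzyloxy)benzaldehyde
Product: 3 3-bromo-2,4,6-tris(benzyloxy)benzaldehyde
Conditions: NBS (1.05 equiv), MeCN, 0 °C to rt
Reagents that add atoms: N-bromosuccinimide, O=C1CCC(=O)N1Br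
Why: Electrophilic aromatic bromination; ring D is the only activated arene present and its two free carbons are equivalent, so no regiochemical question arises, and the bromine together with the aldehyde slows a second substitution.

Step 3
Reactants: 3 3-bromo-2,4,6-tris(benzyloxy)benzaldehyde; 4 1-[4-(benzyloxy)phenyl]ethan-1-one
Product: 5 (E)-1-[4-(benzyloxy)phenyl]-3-[3-bromo-2,4,6-tris(benzyloxy)phenyl]prop-2-en-1-one
Conditions: KOH (aq.), EtOH/THF, 40 °C
Reagents that add atoms: none
Why: Claisen–Schmidt condensation of a non-enolisable aldehyde with an aryl methyl ketone; dehydration of the aldol by the E1cB path gives the E-enone.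

Step 4
Reactants: 5 (E)-1-[4-(benzyloxy)phenyl]-3-[3-bromo-2,4,6-tris(benzyloxy)phenyl]prop-2-en-1-one; 6 potassium vinyltrifluoroborate
Product: 7 (3R)-1-[4-(benzyloxy)phenyl]-3-[3-bromo-2,4,6-tris(benzyloxy)phenyl]pent-4-en-1-one
Conditions: 6 (3 equiv), [RhCl(C2H4)2]2 (3 mol%), (S,S)-Ph-bod* (6.6 mol%), Et3N (2 equiv), dioxane/H2O 10:1, 60 °C
Reagents that add atoms: none
Why: Rhodium-catalysed asymmetric 1,4-addition of an alkenylboron reagent to an enone: the monovalent rhodium–diene complex takes up the vinyl group by transmetalation, inserts the enone and is released by protonation of the oxa-π-allyl species; the chiral diene differentiates the enone faces and sets C3 as R (catalyst control), and the aryl bromide is inert to this catalyst.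

Step 5
Reactants: 7 (3R)-1-[4-(benzyloxy)phenyl]-3-[3-bromo-2,4,6-tris(benzyloxy)phenyl]pent-4-en-1-one
Product: 8 (1S,3R)-1-[4-(benzyloxy)phenyl]-3-[3-bromo-2,4,6-tris(benzyloxy)phenyl]pent-4-en-1-ol
Conditions: RuCl(p-cymene)[(S,S)-TsDPEN] (2 mol%), HCO2H/Et3N 5:2, CH2Cl2, 30 °C
Reagents that add atoms: none
Why: Noyori-type asymmetric transfer hydrogenation of an aryl alkyl ketone; the (S,S) catalyst should give the (S)-carbinol under catalyst control, and the terminal alkene, aryl bromide and benzyl ethers are inert to the ruthenium hydride; the (S) configuration gives one diastereomer to carry forward and keeps an invertive ring closure open.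

Step 6
Reactants: 8 (1S,3R)-1-[4-(benzyloxy)phenyl]-3-[3-bromo-2,4,6-tris(benzyloxy)phenyl]pent-4-en-1-ol
Product: 9 {[(1S,3R)-1-[4-(benzyloxy)phenyl]-3-[3-bromo-2,4,6-tris(benzyloxy)phenyl]pent-4-en-1-yl]oxy}(tert-butyl)dimethylsilane
Conditions: TBSCl, imidazole, DMF, rt
Reagents that add atoms: tert-butyldimethylsilyl chloride, CC(C)(C)[Si](C)(C)Cl
Why: Standard silylation of a secondary benzylic alcohol; the ether masks the hydroxyl against the amide base of step 8 and the ketenes of step 11.

Step 7
Reactants: 9 {[(1S,3R)-1-[4-(benzyloxy)phenyl]-3-[3-bromo-2,4,6-tris(benzyloxy)phenyl]pent-4-en-1-yl]oxy}(tert-butyl)dimethylsilane; 10 but-3-en-2-one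
Product: 11 (3E,5R,7S)-7-[4-(benzyloxy)phenyl]-5-[3-bromo-2,4,6-tris(benzyloxy)phenyl]-7-(tert-butyldimethylsilyloxy)hept-3-en-2-one
Conditions: 10 (5 equiv), second-generation Hoveyda–Grubbs catalyst RuCl2(H2IMes)(=CH-C6H4-2-O-i-Pr) (5 mol%), CH2Cl2, 40 °C
Reagents that add atoms: none
Why: Olefin cross-metathesis of a terminal alkene with an electron-poor vinyl ketone, which does not homodimerise readily and gives the E-enone; the neutral conditions leave the allylic stereocentre untouched.

Step 8
Reactants: 11 (3E,5R,7S)-7-[4-(benzyloxy)phenyl]-5-[3-bromo-2,4,6-tris(benzyloxy)phenyl]-7-(tert-butyldimethylsilyloxy)hept-3-en-2-one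
Product: 13 (3E,5R,7S)-7-[4-(benzyloxy)phenyl]-5-[3-bromo-2,4,6-tris(benzyloxy)phenyl]-7-(tert-butyldimethylsilyloxy)-1-diazohept-3-en-2-one, via trifluoroacetyl diketone 12 (not isolated)
Conditions: LiN(SiMe3)2, THF, −78 °C; CF3CO2CH2CF3; 5% HCl work-up; then MsN3, Et3N, H2O, MeCN, rt
Reagents that add atoms: methanesulfonyl azide, CS(=O)(=O)N=[N+]=[N-]; 2,2,2-trifluoroethyl trifluoroacetate, O=C(OCC(F)(F)F)C(F)(F)F (its atoms stay only in 12)
Why: Detrifluoroacetylative diazo transfer: the kinetic cross-conjugated enolate of the methyl ketone is trifluoroacetylated at −78 °C, and the activated diketone undergoes Regitz-type diazo transfer with loss of the trifluoroacetyl group as the N-sulfonyl amide; kinetic deprotonation at the methyl group should spare the γ-hydrogen on the stereocentre.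

Step 9
Reactants: 14 ethynyltrimethylsilane
Product: 16 triisopropyl{[(trimethylsilyl)ethynyl]oxy}silane, via lithium silylynolate 15 (not isolated)
Conditions: LiN(SiMe3)2 (2.2 equiv), t-BuOOH, THF, −78 to 0 °C; then i-Pr3SiOTf, −78 to 0 °C
Reagents that add atoms: tert-butyl hydroperoxide, CC(C)(C)OO; triisopropylsilyl trifluoromethanesulfonate, CC(C)[Si](OS(=O)(=O)C(F)(F)F)(C(C)C)C(C)C; lithium bis(trimethylsilyl)amide, [Li]N([Si](C)(C)C)[Si](C)(C)C (its lithium stays only in 15)
Why: Oxenoid oxidation of the lithium acetylide by lithium tert-butyl peroxide gives the ynolate, which the bulky silyl triflate silylates on oxygen, not on carbon; this is the established route from terminal alkynes to triisopropylsilyloxyalkynes.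

Step 10
Reactants: 16 triisopropyl{[(trimethylsilyl)ethynyl]oxy}silane
Product: 17 (ethynyloxy)triisopropylsilane
Conditions: K2CO3 (0.1 equiv), MeOH, 0 °C
Reagents that add atoms: none
Why: Base-catalysed methanolysis of an alkynyl C–SiMe3 bond; methoxide should attack the unhindered trimethylsilyl group much faster than the triisopropylsilyl group on oxygen, which is kept intact by low temperature and short contact.

Step 11
Reactants: 13 (3E,5R,7S)-7-[4-(benzyloxy)phenyl]-5-[3-bromo-2,4,6-tris(benzyloxy)phenyl]-7-(tert-butyldimethylsilyloxy)-1-diazohept-3-en-2-one; 17 (ethynyloxy)triisopropylsilane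
Product: 22 2-{(1R,3S)-3-[4-(benzyloxy)phenyl]-1-[3-bromo-2,4,6-tris(benzyloxy)phenyl]-3-(tert-butyldimethylsilyloxy)propyl}-5-(triisopropylsilyloxy)phenol, via vinylketene 18 (not isolated), via siloxycyclobutenone 19 (not isolated), via dienylketene 20 (not isolated), via cyclohexadienone 21 (not isolated)
Conditions: 17 (2.5 equiv), hν (350 nm, Pyrex), ClCH2CH2Cl, rt; then 80 °C
Reagents that add atoms: none
Why: Irradiation expels N2 from 13 and the alkenyl group migrates to the former diazo carbon (Wolff rearrangement, C5–C6), giving vinylketene 18. The electrophilic ketene carbonyl carbon bonds to the unsubstituted, nucleophilic carbon of ynol ether 17 and the ketene α-carbon to the oxygen-bearing carbon, so the (2+2) adduct is the 3-silyloxy-4-alkenylcyclobutenone 19 (C8–C8a and C6–C7). On warming 19 opens by conrotatory 4π electrocyclisation to dienylketene 20; the opening is reversible, so the isomer with the alkenyl group cis to the ketene is drained by disrotatory 6π electrocyclisation (C4a–C8a), which closes the six-membered ring A as cyclohexadienone 21, and tautomerisation gives phenol 22. The closest known reaction type is the photochemical-Wolff variant of the Danheiser benzannulation of α-diazo enones with triisopropylsilyloxyalkynes. No stereocentre is created, and the transient ring stereocentre of 19 and 21 disappears on aromatisation. The step needs regiocontrol in the (2+2) addition, which the polarity match of ketene and ynol ether secures: the silyloxy group ends meta to the new hydroxyl and para to C4a. It also needs the stereocentre carried from 13 to survive; that centre lies outside the reacting π system and meets neither acid nor base. Light above 300 nm is chosen so that the aryl bromide and the benzyl ethers do not absorb.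

Step 12
Reactants: 22 2-{(1R,3S)-3-[4-(benzyloxy)phenyl]-1-[3-bromo-2,4,6-tris(benzyloxy)phenyl]-3-(tert-butyldimethylsilyloxy)propyl}-5-(triisopropylsilyloxy)phenol
Product: 23 {[(2R,4R)-2-[4-(benzyloxy)phenyl]-4-[3-bromo-2,4,6-tris(benzyloxy)phenyl]-3,4-dihydro-2H-chromen-7-yl]oxy}triisopropylsilane
Conditions: TsOH·H2O (0.2 equiv), CH2Cl2, 0 °C to rt
Reagents that add atoms: none
Why: Acid-catalysed ionisation of the para-benzyloxybenzylic silyl ether and capture of the benzylic carbon by the ortho phenol closes the six-membered ring C (acid-catalysed flavan closure); C2 is set by C4, because under reversible ionisation of O1–C2 the 2,4-cis isomer with both aryl groups pseudo-equatorial on the half-chair should accumulate, and the aryl silyl ether is stable to this acid.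

Step 13
Reactants: 24 dodecanoyl chloride; 25 N,O-dimethylhydroxylamine hydrochloride
Product: 26 N-methoxy-N-methyldodecanamide
Conditions: Et3N (2.2 equiv), CH2Cl2, 0 °C to rt
Reagents that add atoms: none
Why: Acylation of the hydroxylamine by the acid chloride gives the Weinreb amide.

Step 14
Reactants: 23 {[(2R,4R)-2-[4-(benzyloxy)phenyl]-4-[3-bromo-2,4,6-tris(benzyloxy)phenyl]-3,4-dihydro-2H-chromen-7-yl]oxy}triisopropylsilane; 26 N-methoxy-N-methyldodecanamide
Product: 28 1-[2,4,6-tris(benzyloxy)-3-[(2R,4R)-2-[4-(benzyloxy)phenyl]-7-(triisopropylsilyloxy)-3,4-dihydro-2H-chromen-4-yl]phenyl]dodecan-1-one, via aryllithium 27 (not isolated)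
Conditions: t-BuLi (2.1 equiv), THF, −78 °C; then 26, −78 to −20 °C; NH4Cl (aq.)
Reagents that add atoms: tert-butyllithium, [Li]C(C)(C)C (its lithium stays only in 27)
Why: Bromine–lithium exchange at −78 °C is faster than deprotonation of benzylic or ring positions, and the aryllithium adds to the Weinreb amide to a chelated adduct that releases the ketone only on work-up, so over-addition is excluded.

Step 15
Reactants: 28 1-[2,4,6-tris(benzyloxy)-3-[(2R,4R)-2-[4-(benzyloxy)phenyl]-7-(triisopropylsilyloxy)-3,4-dihydro-2H-chromen-4-yl]phenyl]dodecan-1-one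
Product: 29 1-[2,4,6-tris(benzyloxy)-3-[(2R,4R)-2-[4-(benzyloxy)phenyl]-7-hydroxy-3,4-dihydro-2H-chromen-4-yl]phenyl]dodecan-1-one
Conditions: n-Bu4NF, THF, 0 °C; NH4Cl (aq.)
Reagents that add atoms: none
Why: Fluoride cleavage of the aryl silyl ether; benzyl ethers, the ketone and both stereocentres are inert to these conditions.

Step 16
Reactants: 29 1-[2,4,6-tris(benzyloxy)-3-[(2R,4R)-2-[4-(benzyloxy)phenyl]-7-hydroxy-3,4-dihydro-2H-chromen-4-yl]phenyl]dodecan-1-one
Product: 30 1-[2,4,6-trihydroxy-3-[(2R,4R)-7-hydroxy-2-(4-hydroxyphenyl)-3,4-dihydro-2H-chromen-4-yl]phenyl]dodecan-1-one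
Conditions: H2 (1 atm), Pd/C, EtOAc/MeOH, rt
Reagents that add atoms: none
Why: Hydrogenolysis of the four benzyl ethers under neutral conditions; the ketone, which becomes hydrogen-bonded to its ortho hydroxyls as they are freed, and the O1–C2 bond of the flavan are expected to resist at ambient pressure.

## Compound list

1 | 2,4,6-trihydroxybenzaldehyde | O=Cc1c(O)cc(O)cc1O | starting material
2 | 2,4,6-tris(benzyloxy)benzaldehyde | O=Cc1c(OCc2ccccc2)cc(OCc2ccccc2)cc1OCc1ccccc1 | intermediate
3 | 3-bromo-2,4,6-tris(benzyloxy)benzaldehyde | O=Cc1c(OCc2ccccc2)c(Br)c(OCc2ccccc2)cc1OCc1ccccc1 | intermediate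
4 | 1-[4-(benzyloxy)phenyl]ethan-1-one | CC(=O)c1ccc(OCc2ccccc2)cc1 | starting material
5 | (E)-1-[4-(benzyloxy)phenyl]-3-[3-bromo-2,4,6-tris(benzyloxy)phenyl]prop-2-en-1-one | O=C(/C=C/c1c(OCc2ccccc2)c(Br)c(OCc2ccccc2)cc1OCc1ccccc1)c1ccc(OCc2ccccc2)cc1 | intermediate
6 | potassium vinyltrifluoroborate | C=C[B-](F)(F)F.[K+] | starting material
7 | (3R)-1-[4-(benzyloxy)phenyl]-3-[3-bromo-2,4,6-tris(benzyloxy)phenyl]pent-4-en-1-one | C=C[C@@H](CC(=O)c1ccc(OCc2ccccc2)cc1)c1c(OCc2ccccc2)c(Br)c(OCc2ccccc2)cc1OCc1ccccc1 | intermediate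
8 | (1S,3R)-1-[4-(benzyloxy)phenyl]-3-[3-bromo-2,4,6-tris(benzyloxy)phenyl]pent-4-en-1-ol | C=C[C@@H](C[C@H](O)c1ccc(OCc2ccccc2)cc1)c1c(OCc2ccccc2)c(Br)c(OCc2ccccc2)cc1OCc1ccccc1 | intermediate
9 | {[(1S,3R)-1-[4-(benzyloxy)phenyl]-3-[3-bromo-2,4,6-tris(benzyloxy)phenyl]pent-4-en-1-yl]oxy}(tert-butyl)dimethylsilane | C=C[C@@H](C[C@H](O[Si](C)(C)C(C)(C)C)c1ccc(OCc2ccccc2)cc1)c1c(OCc2ccccc2)c(Br)c(OCc2ccccc2)cc1OCc1ccccc1 | intermediate
10 | but-3-en-2-one (methyl vinyl ketone) | CC(=O)C=C | starting material
11 | (3E,5R,7S)-7-[4-(benzyloxy)phenyl]-5-[3-bromo-2,4,6-tris(benzyloxy)phenyl]-7-(tert-butyldimethylsilyloxy)hept-3-en-2-one | CC(=O)/C=C/[C@@H](C[C@H](O[Si](C)(C)C(C)(C)C)c1ccc(OCc2ccccc2)cc1)c1c(OCc2ccccc2)c(Br)c(OCc2ccccc2)cc1OCc1ccccc1 | intermediate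
12 | (5E,7R,9S)-9-[4-(benzyloxy)phenyl]-7-[3-bromo-2,4,6-tris(benzyloxy)phenyl]-9-(tert-butyldimethylsilyloxy)-1,1,1-trifluoronon-5-ene-2,4-dione | O=C(CC(=O)C(F)(F)F)/C=C/[C@@H](C[C@H](O[Si](C)(C)C(C)(C)C)c1ccc(OCc2ccccc2)cc1)c1c(OCc2ccccc2)c(Br)c(OCc2ccccc2)cc1OCc1ccccc1 | intermediate
13 | (3E,5R,7S)-7-[4-(benzyloxy)phenyl]-5-[3-bromo-2,4,6-tris(benzyloxy)phenyl]-7-(tert-butyldimethylsilyloxy)-1-diazohept-3-en-2-one | [N-]=[N+]=CC(=O)/C=C/[C@@H](C[C@H](O[Si](C)(C)C(C)(C)C)c1ccc(OCc2ccccc2)cc1)c1c(OCc2ccccc2)c(Br)c(OCc2ccccc2)cc1OCc1ccccc1 | intermediate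
14 | ethynyltrimethylsilane | C#C[Si](C)(C)C | starting material
15 | lithium 2-(trimethylsilyl)ethynolate | [Li+].[O-]C#C[Si](C)(C)C | intermediate
16 | triisopropyl{[(trimethylsilyl)ethynyl]oxy}silane | C[Si](C)(C)C#CO[Si](C(C)C)(C(C)C)C(C)C | intermediate
17 | (ethynyloxy)triisopropylsilane, i.e. (triisopropylsilyloxy)ethyne | C#CO[Si](C(C)C)(C(C)C)C(C)C | intermediate
18 | (3E,5R,7S)-7-[4-(benzyloxy)phenyl]-5-[3-bromo-2,4,6-tris(benzyloxy)phenyl]-7-(tert-butyldimethylsilyloxy)hepta-1,3-dien-1-one | O=C=C/C=C/[C@@H](C[C@H](O[Si](C)(C)C(C)(C)C)c1ccc(OCc2ccccc2)cc1)c1c(OCc2ccccc2)c(Br)c(OCc2ccccc2)cc1OCc1ccccc1 | intermediate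
19 | 4-{(1E,3R,5S)-5-[4-(benzyloxy)phenyl]-3-[3-bromo-2,4,6-tris(benzyloxy)phenyl]-5-(tert-butyldimethylsilyloxy)pent-1-en-1-yl}-3-(triisopropylsilyloxy)cyclobut-2-en-1-one (epimers at ring C4) | O=C1C=C(O[Si](C(C)C)(C(C)C)C(C)C)C1/C=C/[C@@H](C[C@H](O[Si](C)(C)C(C)(C)C)c1ccc(OCc2ccccc2)cc1)c1c(OCc2ccccc2)c(Br)c(OCc2ccccc2)cc1OCc1ccccc1 | intermediate
20 | (3E,5E,7R,9S)-9-[4-(benzyloxy)phenyl]-7-[3-bromo-2,4,6-tris(benzyloxy)phenyl]-9-(tert-butyldimethylsilyloxy)-3-(triisopropylsilyloxy)nona-1,3,5-trien-1-one | O=C=C\C(O[Si](C(C)C)(C(C)C)C(C)C)=C/C=C/[C@@H](C[C@H](O[Si](C)(C)C(C)(C)C)c1ccc(OCc2ccccc2)cc1)c1c(OCc2ccccc2)c(Br)c(OCc2ccccc2)cc1OCc1ccccc1 | intermediate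
21 | 6-{(1R,3S)-3-[4-(benzyloxy)phenyl]-1-[3-bromo-2,4,6-tris(benzyloxy)phenyl]-3-(tert-butyldimethylsilyloxy)propyl}-3-(triisopropylsilyloxy)cyclohexa-2,4-dien-1-one (epimers at ring C6) | O=C1C=C(O[Si](C(C)C)(C(C)C)C(C)C)C=CC1[C@@H](C[C@H](O[Si](C)(C)C(C)(C)C)c1ccc(OCc2ccccc2)cc1)c1c(OCc2ccccc2)c(Br)c(OCc2ccccc2)cc1OCc1ccccc1 | intermediate
22 | 2-{(1R,3S)-3-[4-(benzyloxy)phenyl]-1-[3-bromo-2,4,6-tris(benzyloxy)phenyl]-3-(tert-butyldimethylsilyloxy)propyl}-5-(triisopropylsilyloxy)phenol | Oc1cc(O[Si](C(C)C)(C(C)C)C(C)C)ccc1[C@@H](C[C@H](O[Si](C)(C)C(C)(C)C)c1ccc(OCc2ccccc2)cc1)c1c(OCc2ccccc2)c(Br)c(OCc2ccccc2)cc1OCc1ccccc1 | intermediate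
23 | {[(2R,4R)-2-[4-(benzyloxy)phenyl]-4-[3-bromo-2,4,6-tris(benzyloxy)phenyl]-3,4-dihydro-2H-chromen-7-yl]oxy}triisopropylsilane | Brc1c(OCc2ccccc2)cc(OCc2ccccc2)c([C@@H]2C[C@H](c3ccc(OCc4ccccc4)cc3)Oc3cc(O[Si](C(C)C)(C(C)C)C(C)C)ccc32)c1OCc1ccccc1 | intermediate
24 | dodecanoyl chloride | CCCCCCCCCCCC(Cl)=O | starting material
25 | N,O-dimethylhydroxylamine hydrochloride | CNOC.Cl | starting material
26 | N-methoxy-N-methyldodecanamide | CCCCCCCCCCCC(=O)N(C)OC | intermediate
27 | {2,4,6-tris(benzyloxy)-3-[(2R,4R)-2-[4-(benzyloxy)phenyl]-7-(triisopropylsilyloxy)-3,4-dihydro-2H-chromen-4-yl]phenyl}lithium | [Li]c1c(OCc2ccccc2)cc(OCc2ccccc2)c([C@@H]2C[C@H](c3ccc(OCc4ccccc4)cc3)Oc3cc(O[Si](C(C)C)(C(C)C)C(C)C)ccc32)c1OCc1ccccc1 | intermediate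
28 | 1-[2,4,6-tris(benzyloxy)-3-[(2R,4R)-2-[4-(benzyloxy)phenyl]-7-(triisopropylsilyloxy)-3,4-dihydro-2H-chromen-4-yl]phenyl]dodecan-1-one | CCCCCCCCCCCC(=O)c1c(OCc2ccccc2)cc(OCc2ccccc2)c([C@@H]2C[C@H](c3ccc(OCc4ccccc4)cc3)Oc3cc(O[Si](C(C)C)(C(C)C)C(C)C)ccc32)c1OCc1ccccc1 | intermediate
29 | 1-[2,4,6-tris(benzyloxy)-3-[(2R,4R)-2-[4-(benzyloxy)phenyl]-7-hydroxy-3,4-dihydro-2H-chromen-4-yl]phenyl]dodecan-1-one | CCCCCCCCCCCC(=O)c1c(OCc2ccccc2)cc(OCc2ccccc2)c([C@@H]2C[C@H](c3ccc(OCc4ccccc4)cc3)Oc3cc(O)ccc32)c1OCc1ccccc1 | intermediate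
30 | 1-[2,4,6-trihydroxy-3-[(2R,4R)-7-hydroxy-2-(4-hydroxyphenyl)-3,4-dihydro-2H-chromen-4-yl]phenyl]dodecan-1-one | CCCCCCCCCCCC(=O)c1c(O)cc(O)c([C@@H]2C[C@H](c3ccc(O)cc3)Oc3cc(O)ccc32)c1O | target

## Step count and risks

Total: 16 steps. Longest linear sequence: 13 steps (steps 1–8, 11, 12, 14, 15, 16). Steps 9 and 10 (alkyne) and step 13 (amide) are side branches.

**Step 11 (key step).** The photogenerated carbene may attack the nearby electron-rich ring D instead of undergoing the Wolff shift. The vinylketene may dimerise before the ynol ether traps it. The thermal cascade may stall at the cyclobutenone, or photolytic loss of bromine may erode the ring D handle. The fallback generates the same vinylketene without light or a diazo group. It sets out from alkene 9: cross-metathesis with but-3-enoic acid (second-generation Hoveyda–Grubbs catalyst, CH2Cl2, 40 °C) should give (3E,5R,7S)-7-[4-(benzyloxy)phenyl]-5-[3-bromo-2,4,6-tris(benzyloxy)phenyl]-7-(tert-butyldimethylsilyloxy)hept-3-enoic acid F1. Neutral chlorination with 1-chloro-N,N,2-trimethylprop-1-en-1-amine should give the acid chloride (3E,5R,7S)-7-[4-(benzyloxy)phenyl]-5-[3-bromo-2,4,6-tris(benzyloxy)phenyl]-7-(tert-butyldimethylsilyloxy)hept-3-enoyl chloride F2. Dehydrochlorination of F2 with Et3N in toluene in the presence of 17 (rt, then 80 °C) forms vinylketene 18 by loss of an α-hydrogen, not the hydrogen on the stereocentre, and the same (2+2)/4π/6π sequence returns to the route at phenol 22.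

**Step 4.** Insertion of the hindered, electron-rich enone into the vinyl–rhodium bond may be slower than protodeboronation of the vinyl reagent. Face selectivity on a doubly ortho-substituted β-aryl enone may be poor, and a rhodium hydride could move the new double bond into conjugation with ring D and erase the stereocentre. The fallback uses an auxiliary and sets out from aldehyde 3:
- Knoevenagel–Doebner condensation with malonic acid (pyridine, piperidine) should give (E)-3-[3-bromo-2,4,6-tris(benzyloxy)phenyl]prop-2-enoic acid F3.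
- Its mixed pivalic anhydride acylates lithiated (4S)-4-phenyl-1,3-oxazolidin-2-one to (4S)-3-{(2E)-3-[3-bromo-2,4,6-tris(benzyloxy)phenyl]prop-2-enoyl}-4-phenyl-1,3-oxazolidin-2-one F4.
- Vinylmagnesium bromide with CuBr·SMe2 (THF, −40 °C) should add to the chelated syn-s-cis imide from the face opposite the phenyl group, giving (4S)-3-{(3R)-3-[3-bromo-2,4,6-tris(benzyloxy)phenyl]pent-4-enoyl}-4-phenyl-1,3-oxazolidin-2-one F5.
- Transamidation with MeNHOMe·HCl and AlMe3 gives (3R)-3-[3-bromo-2,4,6-tris(benzyloxy)phenyl]-N-methoxy-N-methylpent-4-enamide F6.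
- [4-(Benzyloxy)phenyl]magnesium bromide then returns to the route at ketone 7.

**Step 10.** Methanolysis may cleave the O–Si bond of the ynol ether (the ynolate is a good leaving group) in competition with the C–Si bond, and the volatile product may be lost on isolation. The fallback carries the carbon-bound silyl group through the benzannulation. It sets out from 13 and 16 under the conditions of step 11 and should give 2-{(1R,3S)-3-[4-(benzyloxy)phenyl]-1-[3-bromo-2,4,6-tris(benzyloxy)phenyl]-3-(tert-butyldimethylsilyloxy)propyl}-5-(triisopropylsilyloxy)-6-(trimethylsilyl)phenol F7. The β-silyl group reinforces the regiochemistry of the (2+2) step. TsOH·H2O in CH2Cl2 then closes ring C and removes the aryl–SiMe3 group by ipso-protonation at the carbon between the two oxygens, returning to the route at flavan 23.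

**Step 12.** Ring closure under kinetic control may give the 2,4-trans isomer if re-ionisation of O1–C2 is slow. Prolonged acid may also ionise the C4–C1' bond through ipso-protonation of ring D and scramble C4, or divert the cation to the styrene. The fallback is stereospecific and sets out from 22. HF·pyridine (THF/pyridine, 0 °C) cleaves only the alkyl silyl ether, giving 2-{(1R,3S)-3-[4-(benzyloxy)phenyl]-1-[3-bromo-2,4,6-tris(benzyloxy)phenyl]-3-hydroxypropyl}-5-(triisopropylsilyloxy)phenol F8. Mitsunobu etherification (PPh3, DIAD, THF, 0 °C) closes O1–C2 with inversion of the (S)-carbinol to (2R) and returns to the route at 23.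

**Step 14.** The hindered aryllithium may act as a base and not as a nucleophile: deprotonation of the amide α-methylene, or N–O cleavage of the Weinreb amide with loss of formaldehyde, returns protonated arene. The fallback uses a more electrophilic partner and sets out from aryllithium 27. Addition to dodecanal should give 1-[2,4,6-tris(benzyloxy)-3-[(2R,4R)-2-[4-(benzyloxy)phenyl]-7-(triisopropylsilyloxy)-3,4-dihydro-2H-chromen-4-yl]phenyl]dodecan-1-ol F9 as a mixture of carbinol epimers. Dess–Martin oxidation returns to the route at ketone 28.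

## Further compounds

F1 | step 11 | (3E,5R,7S)-7-[4-(benzyloxy)phenyl]-5-[3-bromo-2,4,6-tris(benzyloxy)phenyl]-7-(tert-butyldimethylsilyloxy)hept-3-enoic acid | OC(=O)C/C=C/[C@@H](C[C@H](O[Si](C)(C)C(C)(C)C)c1ccc(OCc2ccccc2)cc1)c1c(OCc2ccccc2)c(Br)c(OCc2ccccc2)cc1OCc1ccccc1
F2 | step 11 | (3E,5R,7S)-7-[4-(benzyloxy)phenyl]-5-[3-bromo-2,4,6-tris(benzyloxy)phenyl]-7-(tert-butyldimethylsilyloxy)hept-3-enoyl chloride | ClC(=O)C/C=C/[C@@H](C[C@H](O[Si](C)(C)C(C)(C)C)c1ccc(OCc2ccccc2)cc1)c1c(OCc2ccccc2)c(Br)c(OCc2ccccc2)cc1OCc1ccccc1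
F3 | step 4 | (E)-3-[3-bromo-2,4,6-tris(benzyloxy)phenyl]prop-2-enoic acid | OC(=O)/C=C/c1c(OCc2ccccc2)c(Br)c(OCc2ccccc2)cc1OCc1ccccc1
F4 | step 4 | (4S)-3-{(2E)-3-[3-bromo-2,4,6-tris(benzyloxy)phenyl]prop-2-enoyl}-4-phenyl-1,3-oxazolidin-2-one | O=C(/C=C/c1c(OCc2ccccc2)c(Br)c(OCc2ccccc2)cc1OCc1ccccc1)N1[C@@H](c2ccccc2)COC1=O
F5 | step 4 | (4S)-3-{(3R)-3-[3-bromo-2,4,6-tris(benzyloxy)phenyl]pent-4-enoyl}-4-phenyl-1,3-oxazolidin-2-one | C=C[C@@H](CC(=O)N1[C@@H](c2ccccc2)COC1=O)c1c(OCc2ccccc2)c(Br)c(OCc2ccccc2)cc1OCc1ccccc1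
F6 | step 4 | (3R)-3-[3-bromo-2,4,6-tris(benzyloxy)phenyl]-N-methoxy-N-methylpent-4-enamide | C=C[C@@H](CC(=O)N(C)OC)c1c(OCc2ccccc2)c(Br)c(OCc2ccccc2)cc1OCc1ccccc1
F7 | step 10 | 2-{(1R,3S)-3-[4-(benzyloxy)phenyl]-1-[3-bromo-2,4,6-tris(benzyloxy)phenyl]-3-(tert-butyldimethylsilyloxy)propyl}-5-(triisopropylsilyloxy)-6-(trimethylsilyl)phenol | Oc1c([Si](C)(C)C)c(O[Si](C(C)C)(C(C)C)C(C)C)ccc1[C@@H](C[C@H](O[Si](C)(C)C(C)(C)C)c1ccc(OCc2ccccc2)cc1)c1c(OCc2ccccc2)c(Br)c(OCc2ccccc2)cc1OCc1ccccc1
F8 | step 12 | 2-{(1R,3S)-3-[4-(benzyloxy)phenyl]-1-[3-bromo-2,4,6-tris(benzyloxy)phenyl]-3-hydroxypropyl}-5-(triisopropylsilyloxy)phenol | Oc1cc(O[Si](C(C)C)(C(C)C)C(C)C)ccc1[C@@H](C[C@H](O)c1ccc(OCc2ccccc2)cc1)c1c(OCc2ccccc2)c(Br)c(OCc2ccccc2)cc1OCc1ccccc1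
F9 | step 14 | 1-[2,4,6-tris(benzyloxy)-3-[(2R,4R)-2-[4-(benzyloxy)phenyl]-7-(triisopropylsilyloxy)-3,4-dihydro-2H-chromen-4-yl]phenyl]dodecan-1-ol (both carbinol epimers) | CCCCCCCCCCCC(O)c1c(OCc2ccccc2)cc(OCc2ccccc2)c([C@@H]2C[C@H](c3ccc(OCc4ccccc4)cc3)Oc3cc(O[Si](C(C)C)(C(C)C)C(C)C)ccc32)c1OCc1ccccc1
A1 | alternative 1 | methyl 2-[(2R,4S)-7-(benzyloxy)-2-[4-(benzyloxy)phenyl]-3,4-dihydro-2H-chromen-4-yl]-3,5,7-trioxooctadecanoate | CCCCCCCCCCCC(=O)CC(=O)CC(=O)C(C(=O)OC)[C@@H]1C[C@H](c2ccc(OCc3ccccc3)cc2)Oc2cc(OCc3ccccc3)ccc21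
A2 | alternative 1 | 1-[3-[(2R,4R)-7-(benzyloxy)-2-[4-(benzyloxy)phenyl]-3,4-dihydro-2H-chromen-4-yl]-2,4,6-trihydroxyphenyl]dodecan-1-one | CCCCCCCCCCCC(=O)c1c(O)cc(O)c([C@@H]2C[C@H](c3ccc(OCc4ccccc4)cc3)Oc3cc(OCc4ccccc4)ccc32)c1O
A3 | alternative 2 | 6-(benzyloxy)-2-[4-(benzyloxy)phenyl]-3-[2,4,6-tris(benzyloxy)phenyl]-1-benzofuran | o1c(-c2ccc(OCc3ccccc3)cc2)c(-c2c(OCc3ccccc3)cc(OCc3ccccc3)cc2OCc2ccccc2)c2ccc(OCc3ccccc3)cc12
A4 | alternative 2 | 7-(benzyloxy)-2-[4-(benzyloxy)phenyl]-3-chloro-4-[2,4,6-tris(benzyloxy)phenyl]chromenylium chloride | [o+]1c(-c2ccc(OCc3ccccc3)cc2)c(Cl)c(-c2c(OCc3ccccc3)cc(OCc3ccccc3)cc2OCc2ccccc2)c2ccc(OCc3ccccc3)cc12.[Cl-]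
A5 | alternative 3 | (3R)-6-(benzyloxy)-3-[2,4,6-tris(benzyloxy)phenyl]-2,3-dihydro-1H-inden-1-one | c1ccc(COc2cc(OCc3ccccc3)c([C@@H]3CC(=O)c4cc(OCc5ccccc5)ccc43)c(OCc3ccccc3)c2)cc1
A6 | alternative 3 | (4R)-7-(benzyloxy)-4-[2,4,6-tris(benzyloxy)phenyl]-3,4-dihydro-2H-chromen-2-one | c1ccc(COc2cc(OCc3ccccc3)c([C@@H]3CC(=O)Oc4cc(OCc5ccccc5)ccc43)c(OCc3ccccc3)c2)cc1
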